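# Proposal: (−)-Thujaplicatin by enantioselective (2+2) photocycloaddition and reductive opening of the cyclobutane

## The problem

(−)-Thujaplicatin (16) is a trans-α,β-dibenzyl-γ-butyrolactone. Lactone carbon C3 (R) carries ring B (3,4-dihydroxy-5-methoxyphenyl) through the methylene C7', and C4 (R) carries ring A (4-hydroxy-3-methoxyphenyl) through the methylene C7. The skeleton is an unsymmetrical union of two C6–C3 units through the C3–C4 bond, so two different cinnamyl-type halves must be joined in one orientation and a symmetrical dimerization is excluded. Of the two adjacent stereocentres only C4 is configurationally fixed. C3 is α to the lactone carbonyl and epimerizable, with the trans isomer favoured, so C4 must be set absolutely and C3 either set with it or allowed to follow it. There is no further ring or stereocentre from which control could be relayed. The three phenols, two of them a catechol next to a methoxy group, are easily oxidized in base and air and make both rings strongly nucleophilic. The two methyl ethers must survive whatever removes the other oxygen protecting groups, and a 1,2,3-trioxygenated ring such as ring B tends to lose its central oxygen under careless electron-transfer conditions. The feature that opens the chosen route is that C7 and C7' are both benzylic methylene groups in a 1,4-relation across C3–C4. A temporary C7–C7' bond turns C3, C4, C7 and C7' into a 1,2-diaryl cyclobutane, the formal (2+2) adduct of a ring B cinnamoyl unit and a ring A coniferyl-type alkene, and this strained, doubly benzylic bond can be cut again by electron transfer.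

## Retrosynthesis

**Lactone C2–O1 bond and the last protecting groups (16 ⇒ 15 ⇒ 14 ⇒ 13).** Target 16 comes from lactone 15 by loss of the methoxymethyl group, 15 from hydroxy acid 14 by lactonization, and 14 from silyl ether 13. Cutting the ester C–O bond and not a ring C–C bond keeps C2 at the acid level and C5 at the alcohol level from the fragments onward. The position of the carbonyl, next to the carbon bearing the ring B benzyl group, therefore never depends on a selective oxidation of a diol. 13 is hardly smaller, but it is an open chain in which every group still to be removed is acid-labile. The forward step must cleave a silyl ether and an acetal and close the lactone in one acidic medium without touching the methyl ethers, the stereocentres or the free catechol.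

**Temporary C7–C7' bond (13 ⇒ 12).** In the backward direction C7 and C7' of 13 are joined, giving cyclobutane acid 12. The neighbouring cuts, C3–C7' or C4–C7 (enolate benzylation, conjugate addition), build the two centres in separate events. The temporary bond instead places C3 and C4 in a four-membered ring whose all-trans isomer maps onto the trans lactone and which is a (2+2) adduct. The forward reaction must cleave exactly this bond, the only ring bond that is benzylic at both ends; lithium in ammonia should break it once one arene has taken up an electron. The protecting groups of 12 are chosen for that step: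

- Ring B carries benzyl ethers. They are lost at once and leave a catecholate that can neither be reduced further nor expel its central oxygen.
- Ring A carries a methoxymethyl ether. It has no π system of its own, so ring A stays a neutral arene able to accept the electron. A benzyl ether here would leave a phenoxide before the ring has opened.
- The carbonyl is a lithium carboxylate. An ester or acyl azole would take the electron itself and break C3–C7' or C3–C4 through a ketyl.
- The C5 oxygen stays silylated.

**Acyl C2–N bond (12 ⇒ 11).** Acid 12 is the hydrolysis product of N-acyl pyrazole 11. The pyrazole is not a protecting group but the two-point binding site for the chiral Lewis acid of the preceding step. It is preferred to an ester or an imide because cold hydroxide removes it.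

**C3–C4 and C7–C7' (11 ⇒ 6 + 10).** Cutting these two ring bonds of 11 gives enoyl pyrazole 6 and cinnamyl silyl ether 10, two achiral (E)-alkenes of similar size. The other pairing (C3–C7' and C4–C7) would lead to a stilbene and a γ-silyloxy enoyl unit. A stilbene is a low-energy triplet sink, and its two ends are too alike to decide which aryl group ends up next to C3. The chosen pairing fixes the orientation through a diradical that is benzylic at both ends. It also lets one chiral catalyst, bound to 6, set C3 directly and C4 by relay. The forward step must form two C–C bonds, one ring and four stereocentres, of which only the C3/C4 pair has to be right.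

**Ring B fragment (6 ⇒ 4 + 5; 4 ⇒ 2; 2 ⇒ 1).** The N-acyl bond of 6 is cut to cinnamic acid 4 and 3,5-dimethylpyrazole 5. The C=C bond of 4 is cut to aldehyde 2 and malonic acid (through the arylidenemalonic acid 3). The two benzyl ethers of 2 lead back to commercial 3,4-dihydroxy-5-methoxybenzaldehyde 1, in which the three oxygens of ring B are already differentiated.

**Ring A fragment (10 ⇒ 9 ⇒ 8 ⇒ 7).** The O–Si bond of 10 is cut to allylic alcohol 9, 9 is the reduction product of enoate 8, and the methoxymethyl ether of 8 leads back to commercial methyl ferulate 7. The alkene geometry is bought with 7 and carried through.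

## Roads not taken

**Alternative 1:** Ring B is taken apart instead of the lactone core. Two of its ring bonds are cut so that the arene arises last from the lactone-bearing cyclobutenone A1 and di-tert-butoxyethyne A2.
- Forward key step: irradiation opens A1 to its vinylketene, A2 adds across the ketene, and electrocyclic opening, 6π closure and tautomerization give phenol A3. The new hydroxyl group is the one to be methylated and the two tert-butyl ethers are the future catechol.
- Merits: the three oxygens of ring B emerge fully differentiated, and the end game (O-methylation, acid, hydrogenolysis) never exposes an oxygenated arene to electron transfer.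
- Weak points: the step forms neither C3–C4 nor a stereocentre. The trans lactone must therefore already exist, made by some other asymmetric method and carried with a sensitive cyclobutenone in its side chain. A2 is a thermally fragile alkyne that needs several steps of its own. The differentiation it offers is already bought with aldehyde 1.
- Comparison: this road is clearly longer and leaves the stereodiad unsolved. It is better only in the mildness of its final steps. The chosen plan sets against that a ten-step sequence in which one step creates the whole C3–C4 array.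

**Alternative 2:** The two bonds from the lactone to the benzylic carbons, C4–C7 and C3–C7', are cut. This gives three components: the ring A dithiane A4, (5R)-5-menthyloxyfuran-2(5H)-one A5 and the ring B benzyl bromide A6.
- Forward key step: lithiated A4 adds to C4 of A5 anti to the alkoxy group, and the lactone enolate is benzylated by A6 anti to the new substituent in the same flask, giving A7.
- Merits: conjugate addition–alkylation on 5-alkoxybutenolides is a proven entry to trans-dibenzylbutyrolactones. Both stereocentres arise in one operation under control of a cheap auxiliary, the trans relation is set directly, and no step depends on electron transfer to an oxygenated arene.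
- Weak points: chirality is stoichiometric. The dithiane must be removed with a large excess of a nickel reagent. The acetal carbon C5 must be brought to CH2 by ring opening, hydride reduction and relactonization, and a debenzylation still follows. A4 and A6 each need two to three steps, and the coupling is cryogenic organolithium chemistry on a base-sensitive furanone.
- Comparison: in step count the two plans are about equal. In security of precedent this road is ahead of the chosen one, whose steps 7 and 9 both extend known reactions to more demanding substrates. The chosen plan sets against it catalytic control of absolute configuration, the two natural monomer types as the only carbon sources, room-temperature assembly of the whole skeleton in one step, and no sulfur, nickel or auxiliary recovery. These are gains in economy, not in certainty.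

**Alternative 3:** The C4–C5 bond is cut and C5 is delivered as a silylmethyl radical from the oxygen of a C7 carbinol. The precursor is the bromomethylsilyl ether A8.
- Forward key step: under tin hydride chain conditions the radical adds 5-exo to C4 of the enoate and closes the temporary oxasilolane A9. Oxidative cleavage of the C–Si bond then frees the C5 hydroxyl group, which lactonizes onto the ester.
- Merits: 5-exo cyclization of tethered radicals is dependable, is indifferent to oxygenated arenes, and places C4 trans to the aryl-bearing carbon by 1,2-induction.
- Weak points: the controlling stereocentre, the C7 carbinol, is not part of the target. It must first be made enantioselectively and later removed by benzylic deoxygenation. C3 arises from an uncontrolled hydrogen transfer and has to be equilibrated at the lactone stage. A8 needs some five steps, and stoichiometric tin, a peroxide oxidation next to electron-rich arenes and the deoxygenation push the count well beyond ten.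
- Comparison: this road is more predictable step by step, which the chosen plan cannot claim for its ring opening. It is several steps longer, spends a stereocentre that is thrown away, and controls only one of the two centres of the target.

Key step: step 7

Assumption: by analogy with simpler N-enoyl pyrazoles the rhodium complex is taken to expose only one enoyl face, and the enantiomer used is the one that leads to the (3R) series; the first experiment shows which this is.

## Route

Step 1
Reactants: 1 3,4-dihydroxy-5-methoxybenzaldehyde
Product: 2 3,4-bis(benzyloxy)-5-methoxybenzaldehyde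
Conditions: BnBr (2.4 equiv), K2CO3 (3 equiv), DMF, 60 °C
Reagents that add atoms: benzyl bromide, BrCc1ccccc1
Why: Williamson ether synthesis on both phenoxides; the aldehyde and the methyl ether are inert to carbonate and benzyl bromide.

Step 2
Reactants: 2 3,4-bis(benzyloxy)-5-methoxybenzaldehyde
Product: 4 (E)-3-[3,4-bis(benzyloxy)-5-methoxyphenyl]prop-2-enoic acid, via arylidenemalonic acid 3 (not isolated)
Conditions: malonic acid (2 equiv), piperidine (0.1 equiv), pyridine, 100 °C
Reagents that add atoms: malonic acid, OC(=O)CC(=O)O
Why: Knoevenagel condensation with Doebner decarboxylation; the decarboxylation delivers the conjugated (E)-acid, the thermodynamically favoured geometry.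

Step 3
Reactants: 4 (E)-3-[3,4-bis(benzyloxy)-5-methoxyphenyl]prop-2-enoic acid; 5 3,5-dimethyl-1H-pyrazole
Product: 6 (E)-3-[3,4-bis(benzyloxy)-5-methoxyphenyl]-1-(3,5-dimethyl-1H-pyrazol-1-yl)prop-2-en-1-one
Conditions: DCC (1.1 equiv), DMAP (0.1 equiv), CH2Cl2, 0 °C → rt
Reagents that add atoms: none
Why: Carbodiimide-mediated N-acylation of the pyrazole (Steglich-type coupling), the usual way to N-enoyl pyrazoles; the alkene geometry is not affected.

Step 4
Reactants: 7 methyl (E)-3-(4-hydroxy-3-methoxyphenyl)prop-2-enoate (methyl ferulate)
Product: 8 methyl (E)-3-[3-methoxy-4-(methoxymethoxy)phenyl]prop-2-enoate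
Conditions: MOMCl (1.5 equiv), K2CO3 (2 equiv), acetone, 0 °C → rt
Reagents that add atoms: chloromethyl methyl ether, COCCl
Why: O-Alkylation of the phenoxide by the α-chloro ether (acetal formation); the enoate does not react with carbonate under these conditions.

Step 5
Reactants: 8 methyl (E)-3-[3-methoxy-4-(methoxymethoxy)phenyl]prop-2-enoate
Product: 9 (E)-3-[3-methoxy-4-(methoxymethoxy)phenyl]prop-2-en-1-ol
Conditions: i-Bu2AlH (2.4 equiv), CH2Cl2, −78 °C; aq. potassium sodium tartrate
Reagents that add atoms: none
Why: 1,2-Reduction of an α,β-unsaturated ester to the allylic alcohol by i-Bu2AlH, which does not reduce the conjugated C=C bond or the acetal.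

Step 6
Reactants: 9 (E)-3-[3-methoxy-4-(methoxymethoxy)phenyl]prop-2-en-1-ol
Product: 10 tert-butyl{[(E)-3-[3-methoxy-4-(methoxymethoxy)phenyl]prop-2-en-1-yl]oxy}dimethylsilane
Conditions: TBSCl (1.2 equiv), imidazole (2 equiv), CH2Cl2, 0 °C → rt
Reagents that add atoms: tert-butyldimethylsilyl chloride, CC(C)(C)[Si](C)(C)Cl
Why: Standard silylation of a primary alcohol; the silyl ether masks the C5 oxygen through the photoreaction and the reductive opening and adds bulk next to C4.

Step 7
Reactants: 6 (E)-3-[3,4-bis(benzyloxy)-5-methoxyphenyl]-1-(3,5-dimethyl-1H-pyrazol-1-yl)prop-2-en-1-one; 10 tert-butyl{[(E)-3-[3-methoxy-4-(methoxymethoxy)phenyl]prop-2-en-1-yl]oxy}dimethylsilane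
Product: 11 {(1R,2S,3S,4R)-2-[3,4-bis(benzyloxy)-5-methoxyphenyl]-4-{[tert-butyl(dimethyl)silyl]oxymethyl}-3-[3-methoxy-4-(methoxymethoxy)phenyl]cyclobutyl}(3,5-dimethyl-1H-pyrazol-1-yl)methanone (all-trans; cyclobutane C1 = lignan C3, C2 = C7', C3 = C7, C4 = lignan C4)
Conditions: [Rh(C^N)2(MeCN)2]PF6 (4 mol %, of the handedness that delivers 11 as drawn; C^N = C,N-cyclometalated 5-tert-butyl-2-phenylbenzothiazole; trivalent rhodium), 10 (3 equiv), acetone, blue LEDs (450 nm), rt, N2
Reagents that add atoms: none
Why: Visible-light (2+2) photocycloaddition at a chiral rhodium Lewis acid, the known reaction of N-enoyl pyrazoles and 2-enoyl imidazoles with styrenes, applied here to a 1,2-disubstituted styrene. N,O-Chelation of 6 to trivalent rhodium moves its absorption into the blue, so that only catalyst-bound 6 is excited and a racemic background path should be negligible; intersystem crossing gives a triplet that bonds through its α-carbon (C3) to C4 of 10. The 1,4-diradical so formed is benzylic at both ends (C7 and C7'), which secures the head-to-head orientation, and after spin inversion the cyclobutane closes by radical–radical combination of C7 and C7' (stepwise diradical closure, not a concerted process). C3 is set by the catalyst: a tert-butyl group of one cyclometalated ligand covers one face of the chelated enoyl plane, so the alkene adds to the open face. C4 is set relative to C3 in the first bond formation, in which the silyloxymethyl group turns away from the metal-bound acyl group; the bulky silyl ether is chosen to reinforce this trans topology. C7 and C7' are set in the closure, where each aryl group goes trans to its ring neighbours, the arrangement of least strain. The step needs head-to-head regioselectivity, face selectivity at C3 and trans selectivity at C3/C4; isomers at C7 or C7' converge later because both centres become CH2, whereas any C3/C4-cis isomer is removed by chromatography at this stage. The (E) geometry of 10 need not survive, since the C7 radical rotates before closure.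

Step 8
Reactants: 11 {(1R,2S,3S,4R)-2-[3,4-bis(benzyloxy)-5-methoxyphenyl]-4-{[tert-butyl(dimethyl)silyl]oxymethyl}-3-[3-methoxy-4-(methoxymethoxy)phenyl]cyclobutyl}(3,5-dimethyl-1H-pyrazol-1-yl)methanone
Product: 12 (1R,2S,3S,4R)-2-[3,4-bis(benzyloxy)-5-methoxyphenyl]-4-{[tert-butyl(dimethyl)silyl]oxymethyl}-3-[3-methoxy-4-(methoxymethoxy)phenyl]cyclobutane-1-carboxylic acid
Conditions: LiOH·H2O (3 equiv), THF/H2O 3:1, 0 °C → rt; then 1 M HCl to pH 3–4 at 0 °C
Reagents that add atoms: lithium hydroxide, [Li+].[OH-]
Why: Hydrolysis of an activated amide (N-acyl pyrazole) by cold hydroxide; C3 already sits trans to both ring neighbours, its most stable arrangement, so enolization cannot erode it, and the silyl, methoxymethyl and benzyl ethers are stable to these conditions.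

Step 9
Reactants: 12 (1R,2S,3S,4R)-2-[3,4-bis(benzyloxy)-5-methoxyphenyl]-4-{[tert-butyl(dimethyl)silyl]oxymethyl}-3-[3-methoxy-4-(methoxymethoxy)phenyl]cyclobutane-1-carboxylic acid
Product: 13 (2R,3R)-3-{[tert-butyl(dimethyl)silyl]oxymethyl}-2-(3,4-dihydroxy-5-methoxybenzyl)-4-[3-methoxy-4-(methoxymethoxy)phenyl]butanoic acid
Conditions: Li (12 equiv), liquid NH3/THF 2:1, −78 °C, 30 min; solid NH4Cl; evaporation, aq. NaH2PO4 (pH 3), Ar
Reagents that add atoms: none
Why: Dissolving-metal cleavage of a strained, doubly benzylic C–C bond, known for simple 1,2-diarylcyclobutanes and 1,2-diarylcyclopropanes, run together with Birch-type cleavage of aryl benzyl ethers. The acid is inert as its lithium carboxylate; ring A, kept neutral by the methoxymethyl ether, accepts an electron, the C7–C7' bond of the radical anion breaks with release of about 26 kcal/mol of ring strain, and a second electron and two protons from ammonia leave a CH2 group at C7 and at C7'. The benzyl ethers of ring B are lost as toluene at once, and the catecholate so formed can neither expel its central oxygen nor be reduced further; C3 and C4 are not involved and keep their configuration.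

Step 10
Reactants: 13 (2R,3R)-3-{[tert-butyl(dimethyl)silyl]oxymethyl}-2-(3,4-dihydroxy-5-methoxybenzyl)-4-[3-methoxy-4-(methoxymethoxy)phenyl]butanoic acid
Product: 16 (−)-thujaplicatin [(3R,4R)-3-(3,4-dihydroxy-5-methoxybenzyl)-4-(4-hydroxy-3-methoxybenzyl)oxolan-2-one], via hydroxy acid 14 (not isolated), via ring A methoxymethyl lactone 15 (not isolated)
Conditions: HCl (1.25 M in MeOH), 45 °C, Ar
Reagents that add atoms: none
Why: Acid-catalysed methanolysis of the primary silyl ether, lactonization of the γ-hydroxy acid (intramolecular acyl substitution to the five-membered ring) and methanolysis of the aryl methoxymethyl acetal, whose cation is trapped by the solvent as dimethoxymethane. No bond to C3 or C4 is broken, acid does not epimerize C3, and the trans lactone is also the thermodynamic isomer.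

## Compound list

1 | 3,4-dihydroxy-5-methoxybenzaldehyde | COc1cc(C=O)cc(O)c1O | starting material
2 | 3,4-bis(benzyloxy)-5-methoxybenzaldehyde | COc1cc(C=O)cc(OCc2ccccc2)c1OCc1ccccc1 | intermediate
3 | 2-[3,4-bis(benzyloxy)-5-methoxybenzylidene]malonic acid (not isolated) | COc1cc(C=C(C(=O)O)C(=O)O)cc(OCc2ccccc2)c1OCc1ccccc1 | intermediate
4 | (E)-3-[3,4-bis(benzyloxy)-5-methoxyphenyl]prop-2-enoic acid | COc1cc(/C=C/C(=O)O)cc(OCc2ccccc2)c1OCc1ccccc1 | intermediate
5 | 3,5-dimethyl-1H-pyrazole | Cc1cc(C)[nH]n1 | starting material
6 | (E)-3-[3,4-bis(benzyloxy)-5-methoxyphenyl]-1-(3,5-dimethyl-1H-pyrazol-1-yl)prop-2-en-1-one | Cc1cc(C)n(n1)C(=O)/C=C/c1cc(OCc2ccccc2)c(OCc2ccccc2)c(OC)c1 | intermediate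
7 | methyl (E)-3-(4-hydroxy-3-methoxyphenyl)prop-2-enoate (methyl ferulate) | COC(=O)/C=C/c1ccc(O)c(OC)c1 | starting material
8 | methyl (E)-3-[3-methoxy-4-(methoxymethoxy)phenyl]prop-2-enoate | COC(=O)/C=C/c1ccc(OCOC)c(OC)c1 | intermediate
9 | (E)-3-[3-methoxy-4-(methoxymethoxy)phenyl]prop-2-en-1-ol | OC/C=C/c1ccc(OCOC)c(OC)c1 | intermediate
10 | tert-butyl{[(E)-3-[3-methoxy-4-(methoxymethoxy)phenyl]prop-2-en-1-yl]oxy}dimethylsilane | CC(C)(C)[Si](C)(C)OC/C=C/c1ccc(OCOC)c(OC)c1 | intermediate
11 | {(1R,2S,3S,4R)-2-[3,4-bis(benzyloxy)-5-methoxyphenyl]-4-{[tert-butyl(dimethyl)silyl]oxymethyl}-3-[3-methoxy-4-(methoxymethoxy)phenyl]cyclobutyl}(3,5-dimethyl-1H-pyrazol-1-yl)methanone | Cc1cc(C)n(n1)C(=O)[C@H]1[C@H](CO[Si](C)(C)C(C)(C)C)[C@@H](c2ccc(OCOC)c(OC)c2)[C@@H]1c1cc(OCc2ccccc2)c(OCc2ccccc2)c(OC)c1 | intermediate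
12 | (1R,2S,3S,4R)-2-[3,4-bis(benzyloxy)-5-methoxyphenyl]-4-{[tert-butyl(dimethyl)silyl]oxymethyl}-3-[3-methoxy-4-(methoxymethoxy)phenyl]cyclobutane-1-carboxylic acid | OC(=O)[C@H]1[C@H](CO[Si](C)(C)C(C)(C)C)[C@@H](c2ccc(OCOC)c(OC)c2)[C@@H]1c1cc(OCc2ccccc2)c(OCc2ccccc2)c(OC)c1 | intermediate
13 | (2R,3R)-3-{[tert-butyl(dimethyl)silyl]oxymethyl}-2-(3,4-dihydroxy-5-methoxybenzyl)-4-[3-methoxy-4-(methoxymethoxy)phenyl]butanoic acid | OC(=O)[C@H](Cc1cc(O)c(O)c(OC)c1)[C@H](CO[Si](C)(C)C(C)(C)C)Cc1ccc(OCOC)c(OC)c1 | intermediate
14 | (2R,3R)-2-(3,4-dihydroxy-5-methoxybenzyl)-3-(hydroxymethyl)-4-[3-methoxy-4-(methoxymethoxy)phenyl]butanoic acid (not isolated) | OC(=O)[C@H](Cc1cc(O)c(O)c(OC)c1)[C@H](CO)Cc1ccc(OCOC)c(OC)c1 | intermediate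
15 | (3R,4R)-3-(3,4-dihydroxy-5-methoxybenzyl)-4-[3-methoxy-4-(methoxymethoxy)benzyl]oxolan-2-one (not isolated) | COCOc1ccc(C[C@H]2COC(=O)[C@@H]2Cc2cc(O)c(O)c(OC)c2)cc1OC | intermediate
16 | (−)-thujaplicatin, (3R,4R)-3-(3,4-dihydroxy-5-methoxybenzyl)-4-(4-hydroxy-3-methoxybenzyl)oxolan-2-one | COc1cc(C[C@H]2COC(=O)[C@@H]2Cc2cc(O)c(O)c(OC)c2)ccc1O | target

## Step count and least certain steps

Total step count: 10. Longest linear sequence: 7 steps (1 → 2 → 4 → 6 → 11 → 12 → 13 → 16; the branch from 7 through 8, 9 and 10 is of equal length).

**Step 7 (key step).** Most likely to go wrong: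
- Unproductive quenching of the rhodium-bound triplet by the electron-rich, 1,2-disubstituted styrene. Energy or electron transfer to 10 would only isomerize or consume the alkene.
- Slow first bond formation at the substituted alkene carbon.
- Poor face selectivity at C4 in that bond formation, which would give C3/C4-cis cyclobutanes and, after opening, material of the wrong series.

Fallback, a covalent auxiliary with triplet sensitization: it sets out from 4 and 10. Acid 4 acylates (S)-4-benzyl-1,3-oxazolidin-2-one through its mixed pivalic anhydride (t-BuCOCl, Et3N, LiCl, THF) to give the N-enoyl oxazolidinone F1. Irradiation of F1 and 10 with blue LEDs and [Ir(dF(CF3)ppy)2(dtbbpy)]PF6 (trivalent iridium) as triplet sensitizer should give head-to-head cyclobutanes by energy transfer to the cinnamoyl unit, the known mode of crossed cycloaddition of cinnamoyl derivatives with styrenes. The diastereomers, now distinguishable through the auxiliary, are separated by chromatography. The all-trans isomer of the wanted series, the cyclobutane imide F2, is cleaved with LiOH/H2O2 (THF/H2O, 0 °C) to acid 12, where the route is rejoined.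

**Step 9.** Most likely to go wrong:
- Electron transfer to ring A may be slower than processes that consume the substrate otherwise: loss of the methoxymethyl or methoxy group from the ring A radical anion, or partial ring reduction on quenching.
- The cyclobutane may survive while the benzyl ethers are lost, since every phenoxide formed makes the molecule harder to reduce.

Fallback, oxidative instead of reductive opening, for which the electron-rich arenes are an asset: it sets out from 12. Electron-transfer photooxygenation (9,10-dicyanoanthracene, O2, MeCN, visible light) oxidizes an alkoxyarene to its radical cation. The C7–C7' bond opens and O2 is taken up to give the 3,6-diaryl-1,2-dioxane F3, a reaction known for 1,2-bis(4-methoxyphenyl)cyclobutanes. Hydrogenolysis (H2, Pd(OH)2 on carbon, EtOAc/AcOH) then cleaves the O–O bond, both benzylic C–O bonds and the two benzyl ethers and returns to 13.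

**Step 10.** Most likely to go wrong:
- Ring substitution of the very electron-rich, unprotected ring B by the methoxymethyl cation released from ring A.
- Oxidation of the free catechol if air is admitted.

Fallback, two separate operations with a sulfur scavenger: it sets out from 13. AcOH/THF/H2O (3:1:1, 40 °C) removes only the silyl ether, hydroxy acid 14 lactonizes, and lactone 15 is isolated. ZnBr2 and n-PrSH in CH2Cl2 at 0 °C then remove the methoxymethyl group, the thiol capturing the methoxymethyl unit before it can attack ring B, and give 16. This path makes no compound outside the compound list (F0).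

**Step 8.** Most likely to go wrong: slow attack of hydroxide on an acyl carbon flanked by two ring substituents, so that enolization of the acyl pyrazole and partial epimerization at C3 compete with hydrolysis.

Fallback, a change of oxidation level instead of acyl substitution: it sets out from 11. NaBH4 (THF/H2O, 0 °C) reduces the acyl pyrazole to the cyclobutylmethanol F4, a reduction known for N-acyl pyrazoles. TEMPO (cat.), NaClO2 and NaOCl (cat.) in MeCN/phosphate buffer (pH 6.7, 35 °C) then oxidize the primary alcohol to acid 12.

## Further compounds

F1 | step 7 | (4S)-4-benzyl-3-{(E)-3-[3,4-bis(benzyloxy)-5-methoxyphenyl]prop-2-enoyl}-1,3-oxazolidin-2-one | O=C1OC[C@H](Cc2ccccc2)N1C(=O)/C=C/c1cc(OCc2ccccc2)c(OCc2ccccc2)c(OC)c1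
F2 | step 7 | (4S)-4-benzyl-3-{[(1R,2S,3S,4R)-2-[3,4-bis(benzyloxy)-5-methoxyphenyl]-4-{[tert-butyl(dimethyl)silyl]oxymethyl}-3-[3-methoxy-4-(methoxymethoxy)phenyl]cyclobutyl]carbonyl}-1,3-oxazolidin-2-one | O=C1OC[C@H](Cc2ccccc2)N1C(=O)[C@H]1[C@H](CO[Si](C)(C)C(C)(C)C)[C@@H](c2ccc(OCOC)c(OC)c2)[C@@H]1c1cc(OCc2ccccc2)c(OCc2ccccc2)c(OC)c1
F3 | step 9 | (4S,5R)-3-[3,4-bis(benzyloxy)-5-methoxyphenyl]-5-{[tert-butyl(dimethyl)silyl]oxymethyl}-6-[3-methoxy-4-(methoxymethoxy)phenyl]-1,2-dioxane-4-carboxylic acid (mixture at dioxane C3 and C6) | OC(=O)[C@@H]1C(c2cc(OCc3ccccc3)c(OCc3ccccc3)c(OC)c2)OOC(c2ccc(OCOC)c(OC)c2)[C@H]1CO[Si](C)(C)C(C)(C)C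
F0 | step 10 | none | none
F4 | step 8 | {(1R,2S,3S,4R)-2-[3,4-bis(benzyloxy)-5-methoxyphenyl]-4-{[tert-butyl(dimethyl)silyl]oxymethyl}-3-[3-methoxy-4-(methoxymethoxy)phenyl]cyclobutyl}methanol | OC[C@H]1[C@H](CO[Si](C)(C)C(C)(C)C)[C@@H](c2ccc(OCOC)c(OC)c2)[C@@H]1c1cc(OCc2ccccc2)c(OCc2ccccc2)c(OC)c1
A1 | alternative 1 | (3R,4R)-4-(4-benzyloxy-3-methoxybenzyl)-3-[(3-oxocyclobut-1-en-1-yl)methyl]oxolan-2-one | COc1cc(C[C@H]2COC(=O)[C@@H]2CC2=CC(=O)C2)ccc1OCc1ccccc1
A2 | alternative 1 | di-tert-butoxyethyne | CC(C)(C)OC#COC(C)(C)C
A3 | alternative 1 | (3R,4R)-4-(4-benzyloxy-3-methoxybenzyl)-3-(3,4-di-tert-butoxy-5-hydroxybenzyl)oxolan-2-one | COc1cc(C[C@H]2COC(=O)[C@@H]2Cc2cc(O)c(OC(C)(C)C)c(OC(C)(C)C)c2)ccc1OCc1ccccc1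
A4 | alternative 2 | 2-(4-benzyloxy-3-methoxyphenyl)-1,3-dithiane | COc1cc(C2SCCCS2)ccc1OCc1ccccc1
A5 | alternative 2 | (5R)-5-[(1R,2S,5R)-menthyloxy]furan-2(5H)-one | O=C1C=C[C@H](O[C@@H]2C[C@H](C)CC[C@H]2C(C)C)O1
A6 | alternative 2 | 3,4-bis(benzyloxy)-5-methoxybenzyl bromide | COc1cc(CBr)cc(OCc2ccccc2)c1OCc1ccccc1
A7 | alternative 2 | trans,trans-3-[3,4-bis(benzyloxy)-5-methoxybenzyl]-4-[2-(4-benzyloxy-3-methoxyphenyl)-1,3-dithian-2-yl]-5-[(1R,2S,5R)-menthyloxy]oxolan-2-one | COc1cc(C2(SCCCS2)[C@H]2[C@H](O[C@@H]3C[C@H](C)CC[C@H]3C(C)C)OC(=O)[C@@H]2Cc2cc(OCc3ccccc3)c(OCc3ccccc3)c(OC)c2)ccc1OCc1ccccc1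
A8 | alternative 3 | methyl (2E,4R)-2-[3,4-bis(benzyloxy)-5-methoxybenzyl]-4-(4-benzyloxy-3-methoxyphenyl)-4-{[(bromomethyl)dimethylsilyl]oxy}but-2-enoate | COC(=O)/C(Cc1cc(OCc2ccccc2)c(OCc2ccccc2)c(OC)c1)=C/[C@@H](O[Si](C)(C)CBr)c1ccc(OCc2ccccc2)c(OC)c1
A9 | alternative 3 | methyl 3-[3,4-bis(benzyloxy)-5-methoxyphenyl]-2-[trans-5-(4-benzyloxy-3-methoxyphenyl)-2,2-dimethyl-1,2-oxasilolan-4-yl]propanoate (C2 of the ester chain unassigned) | COC(=O)C(Cc1cc(OCc2ccccc2)c(OCc2ccccc2)c(OC)c1)[C@@H]1C[Si](C)(C)O[C@H]1c1ccc(OCc2ccccc2)c(OC)c1
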